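**Convention.** Locants follow the target: decalin C1–C10 (ring A = C1–C5 and C10, ring B = C5–C10), side chain C11–C16 from C9 to the lactone carbinol, butenolide C17 (methyl-bearing), C18 and C19 (carbonyl). β is the face of the C10 methyl, α the face of H5.

## Analysis of the target

The target is a C25 hydroxy acid on a trans-fused decalin. C9 carries a chain (C11–C16) with an (E)-trisubstituted C13=C14 alkene that ends in a (16R)-β-methylbutenolide. Six of the seven stereocentres lie on the decalin: quaternary C4 (β-methyl, α-carboxyl), C5 (α-H), C6 (α-OH), the tertiary carbinol C8 (α-OH, β-methyl), C9 (α-H) and quaternary C10 (β-methyl). The seventh, C16, is five bonds from the ring and must be set independently in absolute terms. Sensitive groups are the butenolide (acidic C16–H, opened by base and nucleophiles), the tertiary 8-OH (dehydration in strong acid), the 6-hydroxy acid (can lactonise) and the C13=C14 alkene, which rules out late hydrogenation or epoxidation. The difficulty lies in the two quaternary carbons C4 and C10 on either side of C5, each with a fixed relation to C6, and in closing ring B with a tertiary carbinol at C8 next to the chain-bearing C9. The plan rests on the 4α-carboxyl and the 6α-hydroxyl: both are equatorial and flank C5, so they can be tied into a γ-lactone (C4–C(=O)–O–C6–C5) that the target does not contain. Read as a tether, this lactone joins a 2-methylpenta-2,4-dienoic acid (C1–C4 plus carboxyl) to an allylic alcohol C6–C5=C10, so that one cycloaddition builds ring A with C4, C5 and C10 from the single stereocentre C6.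

## Retrosynthetic reasoning

**34 from 32.** No skeletal bond is cut. The C4 carboxyl and the 6-OH are kept as the lactone until the last step, because it protects both through carbanion, reduction and acylation chemistry. The forward step is a saponification in which the butenolide opens as well and must reclose on acidification.

**32 from 30.** The butenolide is cut at O–C19 and C17=C18, back to the α-hydroxy methyl ketone 30. A butenolide would not survive the sulfone carbanion used earlier, so it is made late by acylation of the C16 hydroxyl and intramolecular Wittig closure under near-neutral conditions.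

**30 from 18 and 26 (via 29 and 28).** The chain is cut at C11–C12. C12 is allylic, so the bond can be made by SN2 attack of a sulfonyl-stabilised C11 carbanion on allylic bromide 26. The alkene geometry and C16 are then made on a small fragment, and the sulfone, which is not allylic, is removed reductively without touching C13=C14.

**26 from 4 and 21.** The fragment is cut at C14–C15: an (E)-alkenyl metal from iodide 4 opens epoxide 21 at its CH2 group. The geometry comes from the carboalumination that gives 3, and C16 from a hydrolytic kinetic resolution of 20.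

**18 from 17.** Ring B is cut at C8–C9. This bond creates the tertiary carbinol and C9 together. It has to be formed without base, because a C8 carbonyl lies β to the lactone oxygen on C6 and any enolate toward C7 would expel the carboxylate. For the same reason a sulfonyl carbanion at C9 adding to a C8 carbonyl was set aside. A ketyl–olefin cyclisation of keto vinyl sulfone 17 is neutral, and the sulfone it leaves on C11 is the handle for the chain.

**17 from 14 (via 16 and 15).** These are functional-group steps on the cycloadduct: saturation of C2=C3, olefination of the C9 aldehyde to the vinyl sulfone, and release of the C8 ketone from its dioxolane only after the basic olefination.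

**14 from 13 (key).** Bonds C4–C5 and C1–C10 are cut, which opens ring A and the lactone and leads back to trienoate 13. Nowhere else can one step set both quaternary carbons and C5 from C6. The formyl group on C10 is chosen as the C9 substituent because it is the oxidation level needed next, it activates the dienophile, and as the endo-directing group it places the tether exo. The forward reaction needs attack on one alkene face and a trans-fused lactone.

**13 from 9 and 10 (via 11 and 12); 9 from 4 and 6 (via 8).** The ester bond is cut to dienoic acid 10 and allylic alcohol 9. C6 is set by oxazaborolidine-catalysed reduction of enone 8, and 8 comes from acylation of the alkenyllithium of 4 with Weinreb amide 6. Iodide 4 serves both branches.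

## Alternatives that were turned down

**Alternative 1:** The chain is cut at C14–C15 and at the C13 methyl.
- Forward step: the but-3-ynyl decalin lactone A2 is methylaluminated syn (Me3Al, Cp2ZrCl2), converted to the alanate, and opens epoxide 21 at CH2 to give homoallylic alcohol A1.
- For: one operation fixes the (E)-alkene, joins the chain and brings in C16. That is shorter on the side chain than the sulfone alkylation and desulfonylation used here.
- Against: it is a side-chain plan only. A2 already holds all six ring stereocentres, so C4, C5 and C10 remain unsolved. The advanced A2 must be exposed to excess Me3Al and n-BuLi next to a strained lactone, and alanate openings normally consume the alkenyl partner in excess.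
- Comparison: on convergence at the chain it is the stronger plan. The chosen route uses the same C14–C15 logic on the small pair 4 and 21, where excess is cheap, and adds what Alternative 1 lacks, a construction of ring A.

**Alternative 2:** The C10 methyl is traced to a cyclopropane across C5–C10.
- Forward step: Et2Zn and CH2I2 cyclopropanate a tetrasubstituted C5=C10 alkene syn to a 6β-hydroxyl to give A3; the C5–CH2 bond is cleaved later.
- For: hydroxyl-directed cyclopropanation has a very predictable facial sense, more so than the endo/exo question in the chosen key step.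
- Against: the directing hydroxyl must be 6β while the target is 6α, so C6 must later be inverted next to a quaternary carbon. Cleavage must break C5–CH2 and not C10–CH2 and must put hydrogen on the α face of C5. C4 has to be set separately with no link to this step.
- Comparison: it secures one centre very reliably. The chosen step sets three and uses C6 in its natural configuration as the controller.

**Alternative 3:** Rings A and B are closed together by cutting C5–C10 and C3–C4.
- Forward step: a Me2AlCl-promoted intramolecular Diels–Alder reaction of an open-chain trienoate gives octalin A4.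
- For: two carbocycles in one step, and the ester sits on the dienophile, so the Lewis acid and polarity are matched. In the chosen step the tether forces a regiochemistry that polarity does not favour.
- Against: C6, the tertiary carbinol C8 and C9 must all be set on an open chain beforehand. The diene terminus C10 carries both a methyl and the chain, so one of them is inside and slows the cycloaddition. The relation of C4/C5/C10 to C6/C8/C9 depends on the conformation of a tether containing a quaternary carbon.
- Comparison: it is stronger in rings per step. The chosen route needs only one catalytically set stereocentre before its cycloaddition and relays it through a rigid five-membered tether.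

Key step: step 9

Assumption: building blocks 5, 10 and 19 are taken as purchasable, and the 6-hydroxy acid is taken not to relactonise at pH 4 because its lactone is trans-fused to both rings.

## Route

Step 1
Reactants: 1 prop-2-yn-1-ol
Product: 3 (E)-3-iodo-2-methylprop-2-en-1-ol, via alkenylalane 2 (not isolated)
Conditions: Me3Al (3 equiv), Cp2ZrCl2 (0.25 equiv), CH2Cl2, 0 °C → rt; then I2, THF, −30 °C
Reagents that add atoms: trimethylaluminium C[Al](C)C; iodine II
Why: Zirconium-catalysed carboalumination adds methyl and aluminium syn across the alkyne with aluminium on the terminal carbon; iodinolysis proceeds with retention, so iodine is cis to the methyl and trans to CH2OH.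

Step 2
Reactants: 3 (E)-3-iodo-2-methylprop-2-en-1-ol
Product: 4 1-{[(E)-3-iodo-2-methylprop-2-enyl]oxymethyl}-4-methoxybenzene
Conditions: NaH, 4-methoxybenzyl chloride, Bu4NI (cat.), THF/DMF, 0 °C → rt
Reagents that add atoms: 4-methoxybenzyl chloride COc1ccc(CCl)cc1
Why: Williamson etherification; the alkenyl iodide cannot eliminate because the neighbouring alkene carbon carries no hydrogen.

Step 3
Reactants: 5 ethyl 2-(2-methyl-1,3-dioxolan-2-yl)acetate
Product: 6 N-methoxy-N-methyl-2-(2-methyl-1,3-dioxolan-2-yl)acetamide
Conditions: MeNHOMe·HCl, i-PrMgCl, THF, −20 → 0 °C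
Reagents that add atoms: N,O-dimethylhydroxylamine hydrochloride CNOC.Cl
Why: Direct aminolysis of the ester by the magnesium amide of N,O-dimethylhydroxylamine (Weinreb amide formation); the ketal is inert to base.

Step 4
Reactants: 4 1-{[(E)-3-iodo-2-methylprop-2-enyl]oxymethyl}-4-methoxybenzene; 6 N-methoxy-N-methyl-2-(2-methyl-1,3-dioxolan-2-yl)acetamide
Product: 8 (3E)-5-[(4-methoxyphenyl)methoxy]-4-methyl-1-(2-methyl-1,3-dioxolan-2-yl)pent-3-en-2-one, via alkenyllithium 7 (not isolated)
Conditions: t-BuLi (2.0 equiv), Et2O, −78 °C; then 6, −78 → 0 °C; aq. NH4Cl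
Reagents that add atoms: none
Why: Iodine–lithium exchange keeps the alkene geometry, and the alkenyllithium acylates the Weinreb amide once because the chelated tetrahedral adduct survives until work-up.

Step 5
Reactants: 8 (3E)-5-[(4-methoxyphenyl)methoxy]-4-methyl-1-(2-methyl-1,3-dioxolan-2-yl)pent-3-en-2-one
Product: 9 (2S,3E)-5-[(4-methoxyphenyl)methoxy]-4-methyl-1-(2-methyl-1,3-dioxolan-2-yl)pent-3-en-2-ol
Conditions: (R)-2-methyl-CBS-oxazaborolidine (0.3 equiv), catecholborane, PhMe, −78 °C
Reagents that add atoms: none
Why: Corey–Bakshi–Shibata reduction; the alkenyl group acts as the large substituent and the CH2 group as the small one, so the (R)-catalyst should give the (S)-allylic alcohol, by analogy with aryl methyl ketones; this sets C6.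

Step 6
Reactants: 9 (2S,3E)-5-[(4-methoxyphenyl)methoxy]-4-methyl-1-(2-methyl-1,3-dioxolan-2-yl)pent-3-en-2-ol; 10 (E)-2-methylpenta-2,4-dienoic acid
Product: 11 (2S,3E)-5-[(4-methoxyphenyl)methoxy]-4-methyl-1-(2-methyl-1,3-dioxolan-2-yl)pent-3-en-2-yl (E)-2-methylpenta-2,4-dienoate
Conditions: EDC·HCl, DMAP, CH2Cl2, 0 °C → rt
Reagents that add atoms: none
Why: Carbodiimide (Steglich) esterification at the carbinol oxygen; no bond to C6 is broken, so the configuration is kept.

Step 7
Reactants: 11 (2S,3E)-5-[(4-methoxyphenyl)methoxy]-4-methyl-1-(2-methyl-1,3-dioxolan-2-yl)pent-3-en-2-yl (E)-2-methylpenta-2,4-dienoate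
Product: 12 (2S,3E)-5-hydroxy-4-methyl-1-(2-methyl-1,3-dioxolan-2-yl)pent-3-en-2-yl (E)-2-methylpenta-2,4-dienoate
Conditions: DDQ, CH2Cl2/pH 7 buffer, 0 °C
Reagents that add atoms: none
Why: Oxidative cleavage of the 4-methoxybenzyl ether; the electron-poor dienoate does not react with DDQ and the buffered medium spares the ketal.

Step 8
Reactants: 12 (2S,3E)-5-hydroxy-4-methyl-1-(2-methyl-1,3-dioxolan-2-yl)pent-3-en-2-yl (E)-2-methylpenta-2,4-dienoate
Product: 13 (2S,3E)-4-methyl-1-(2-methyl-1,3-dioxolan-2-yl)-5-oxopent-3-en-2-yl (E)-2-methylpenta-2,4-dienoate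
Conditions: MnO2, CH2Cl2, rt
Reagents that add atoms: none
Why: Selective oxidation of the primary allylic alcohol to the (E)-enal under neutral conditions; the acyloxy group at C6 is γ to the aldehyde and cannot be eliminated by simple enolisation.

Step 9
Reactants: 13 (2S,3E)-4-methyl-1-(2-methyl-1,3-dioxolan-2-yl)-5-oxopent-3-en-2-yl (E)-2-methylpenta-2,4-dienoate
Product: 14 cycloadduct: ring A cyclohex-2-ene (C2=C3) trans-fused to the γ-lactone C4–C(=O)–O–C6–C5, with 4β-methyl, 5α-H, 10β-methyl, 10α-formyl (C9) and (6S)-C6 bearing the (2-methyl-1,3-dioxolan-2-yl)methyl arm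
Conditions: Me2AlCl (2.2 equiv), CH2Cl2, −78 → −20 °C; Rochelle salt work-up
Reagents that add atoms: none
Why: Me2AlCl binds the formyl oxygen and lowers the LUMO of the (E)-2-methyl-enal, which undergoes a concerted, suprafacial [4+2] cycloaddition with the s-cis dienoate; the closest known reactions are the ester-tethered cyclisations of 2,4-dienoates of allylic alcohols (nona-1,3,8-triene type) and the Lewis-acid-promoted cyclisations of tethered (E)-2-methyl-2-enals. Ring A closes as the six-membered cycloadduct ring through C4–C5 and C1–C10, and the γ-lactone closes in the fused mode because the three-atom tether C(=O)–O–C6 joins diene terminus C4 to dienophile carbon C5; the tether also enforces a regiochemistry that polarity alone would not give. C5 and C10 follow from the (E)-dienophile (C6 cis to the C10 methyl, trans to the formyl carbon) and from the face attacked. That face is fixed by C6: allylic 1,3-strain with the cis methyl on C10 holds C6–H in the alkene plane, so the ester oxygen, and with it the diene, lies on one face and the C7 arm on the other. C4 follows from the endo/exo mode: with the coordinated formyl group endo under C2–C3, C6 is exo and the lactone is trans-fused, which gives 4β-methyl with the carbonyl α. The (E)-diene geometry of acid 10 (carbonyl outside, methyl inside) is what makes the trans-fused product reachable. The step therefore needs face selectivity, secured by the C6 stereocentre, and formyl-endo selectivity, secured by Lewis-acid activation of the only carbonyl conjugated to the dienophile.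

Step 10
Reactants: 14 cycloadduct (C2=C3 alkene, 10α-formyl, dioxolane arm)
Product: 15 saturated lactone aldehyde: ring A cyclohexane trans-fused to the C4–C6 γ-lactone, 4β-methyl, 5α-H, 10β-methyl, 10α-formyl, (6S)-dioxolanylmethyl arm
Conditions: H2 (1 atm), Pd/C, EtOAc, rt
Reagents that add atoms: none
Why: Heterogeneous hydrogenation of the cis-disubstituted ring alkene; the hindered aldehyde, the lactone and the ketal are inert in neutral medium and no stereocentre is formed.

Step 11
Reactants: 15 saturated lactone aldehyde
Product: 16 (E)-vinyl sulfone: as 15 with C10 bearing (E)-CH=CH–SO2Ph (C9=C11) in place of the formyl group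
Conditions: (EtO)2P(O)CH2SO2Ph, NaH, THF, 0 °C → rt
Reagents that add atoms: diethyl [(phenylsulfonyl)methyl]phosphonate CCOP(=O)(CS(=O)(=O)c1ccccc1)OCC
Why: Horner–Wadsworth–Emmons olefination; the aldehyde is non-enolisable and the lactone has no α-hydrogen, so the stabilised anion can only add at C9, and the sulfonyl reagent gives the (E)-alkene.

Step 12
Reactants: 16 (E)-vinyl sulfone with dioxolane arm
Product: 17 keto vinyl sulfone: as 16 with C6 bearing CH2–C(=O)–CH3 (C7, C8 and the C8 methyl)
Conditions: 1 M HCl, THF, rt
Reagents that add atoms: water O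
Why: Acid hydrolysis of the dioxolane; the ketone is released only now because it lies β to the lactone oxygen on C6 and would not have survived the basic olefination (E1cB loss of the carboxylate).

Step 13
Reactants: 17 keto vinyl sulfone
Product: 18 tricyclic lactone sulfone: trans-decalin with the C4–C6 γ-lactone, 8α-hydroxy, 8β-methyl, 9α-H and 9β-CH2SO2Ph (C11)
Conditions: SmI2 (2.5 equiv), HMPA, t-BuOH (2 equiv), THF, −78 → −40 °C
Reagents that add atoms: none
Why: Ketyl–olefin reductive cyclisation (6-exo-trig): the samarium ketyl at C8 adds to the β-carbon C9 of the vinyl sulfone, and the α-sulfonyl radical is reduced and protonated. A chair transition state on the trans-diequatorial C6 and C10 arms should place the vinyl sulfone equatorial (9α-H) and the bulky samarium-bound oxygen equatorial (8α-O, 8β-methyl), trans to the new C9 substituent. The electron-transfer conditions are not basic, so the lactone oxygen on C6 is not eliminated.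

Step 14
Reactants: 19 2-ethenyl-2-methyl-1,3-dioxolane
Product: 20 rac-2-methyl-2-(oxiran-2-yl)-1,3-dioxolane
Conditions: mCPBA, NaHCO3, CH2Cl2, reflux
Reagents that add atoms: 3-chloroperoxybenzoic acid OOC(=O)c1cccc(Cl)c1
Why: Prilezhaev epoxidation of the monosubstituted alkene; bicarbonate buffers the acid so that the ketal survives.

Step 15
Reactants: 20 rac-2-methyl-2-(oxiran-2-yl)-1,3-dioxolane
Product: 21 (R)-2-methyl-2-(oxiran-2-yl)-1,3-dioxolane
Conditions: (S,S)-(salen)Co(OAc) (0.5 mol %; salen = N,N'-bis(3,5-di-tert-butylsalicylidene)cyclohexane-1,2-diamine dianion, trivalent cobalt), H2O (0.55 equiv), THF, 0 °C → rt; distillation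
Reagents that add atoms: none
Why: Hydrolytic kinetic resolution of a terminal epoxide; the (S,S)-catalyst should hydrolyse the (S)-epoxide and leave the (R)-epoxide, whose substituent outranks the ring CH2 as in epichlorohydrin; this sets C16.

Step 16
Reactants: 4 1-{[(E)-3-iodo-2-methylprop-2-enyl]oxymethyl}-4-methoxybenzene; 21 (R)-2-methyl-2-(oxiran-2-yl)-1,3-dioxolane
Product: 23 (1R,3E)-5-[(4-methoxyphenyl)methoxy]-4-methyl-1-(2-methyl-1,3-dioxolan-2-yl)pent-3-en-1-ol, via alkenylmagnesium chloride 22 (not isolated)
Conditions: i-PrMgCl·LiCl, THF, 0 °C → rt; then CuI (10 mol %), 21, −30 → 0 °C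
Reagents that add atoms: none
Why: Iodine–magnesium exchange with retention of geometry, then copper-catalysed opening of the epoxide at its unhindered CH2 group; C16 is not touched and the (E)-alkene places C15 trans to C12.

Step 17
Reactants: 23 (1R,3E)-5-[(4-methoxyphenyl)methoxy]-4-methyl-1-(2-methyl-1,3-dioxolan-2-yl)pent-3-en-1-ol
Product: 24 triethylsilyl ether of 23
Conditions: TESOTf, 2,6-lutidine, CH2Cl2, −78 °C
Reagents that add atoms: triethylsilyl trifluoromethanesulfonate CC[Si](CC)(CC)OS(=O)(=O)C(F)(F)F
Why: Silylation of the hindered secondary alcohol with the reactive triflate; the silyl ether is stable to base and is later removed by acid together with the ketal.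

Step 18
Reactants: 24 triethylsilyl ether of 23
Product: 25 (2E,5R)-2-methyl-5-(2-methyl-1,3-dioxolan-2-yl)-5-(triethylsilyloxy)pent-2-en-1-ol
Conditions: DDQ, CH2Cl2/pH 7 buffer, 0 °C
Reagents that add atoms: none
Why: Oxidative removal of the 4-methoxybenzyl ether; buffered conditions keep the silyl ether and the ketal.

Step 19
Reactants: 25 (2E,5R)-2-methyl-5-(2-methyl-1,3-dioxolan-2-yl)-5-(triethylsilyloxy)pent-2-en-1-ol
Product: 26 {[(1R,3E)-5-bromo-4-methyl-1-(2-methyl-1,3-dioxolan-2-yl)pent-3-enyl]oxy}triethylsilane
Conditions: CBr4, PPh3, 2,6-lutidine, CH2Cl2, 0 °C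
Reagents that add atoms: carbon tetrabromide BrC(Br)(Br)Br
Why: Appel bromination of the primary allylic alcohol without allylic transposition; lutidine scavenges acid.

Step 20
Reactants: 18 tricyclic lactone sulfone; 26 {[(1R,3E)-5-bromo-4-methyl-1-(2-methyl-1,3-dioxolan-2-yl)pent-3-enyl]oxy}triethylsilane
Product: 28 coupled sulfone: 18 alkylated at C11 with the C12–C17 fragment (C11 epimers; 16R; 13E; ketal and silyl ether intact), via dilithio derivative 27 (not isolated)
Conditions: LDA (2.2 equiv), THF, −78 °C; then 26, −78 → −20 °C
Reagents that add atoms: none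
Why: SN2 alkylation of an α-sulfonyl carbanion by a primary allylic bromide; the lactone has no α-hydrogen and a carbonyl shielded by the quaternary C4, so LDA removes only the O–H and C11–H protons. The new centre at C11 is removed in step 21.

Step 21
Reactants: 28 coupled sulfone
Product: 29 desulfonylated lactone: full carbon chain with C17 as its dioxolane and the 16-O-triethylsilyl ether; 8α-OH free
Conditions: 6% Na(Hg), Na2HPO4, MeOH/THF, −20 °C
Reagents that add atoms: none
Why: Reductive desulfonylation by electron transfer; the sulfone is homoallylic and not allylic, so position and geometry of C13=C14 are untouched, and the buffer protects the lactone.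

Step 22
Reactants: 29 desulfonylated lactone
Product: 30 α-hydroxy ketone: (16R)-16-hydroxy-17-oxo side chain on the tricyclic lactone
Conditions: 1 M HCl, THF, rt
Reagents that add atoms: water O
Why: One acid treatment cleaves the triethylsilyl ether and the dioxolane; acidic conditions keep the α-hydroxy ketone from enolising toward C16, and dilute acid at room temperature should leave the tertiary 8-OH.

Step 23
Reactants: 30 α-hydroxy ketone
Product: 32 butenolide lactone: the target with its C4 carboxyl and 6α-oxygen still joined as the γ-lactone, via phosphoranylidene acetate 31 (not isolated)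
Conditions: Ph3P=C=C=O, PhMe, 80 °C
Reagents that add atoms: (triphenylphosphoranylidene)ketene O=C=C=P(c1ccccc1)(c1ccccc1)c1ccccc1
Why: The ketene ylide acylates the C16 hydroxyl to an ester ylide, which closes by intramolecular Wittig reaction on the adjacent ketone to the β-methylbutenolide; the 6-oxygen is masked in the lactone and the tertiary 8-OH is too hindered to compete.

Step 24
Reactants: 32 butenolide lactone
Product: 34 target hydroxy acid CNP0387770.1, via dilithium dicarboxylate 33 (not isolated)
Conditions: LiOH (8 equiv), THF/MeOH/H2O, 40 °C; then 0.5 M HCl to pH 4, 0 °C → rt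
Reagents that add atoms: lithium hydroxide [Li+].[OH-]
Why: Saponification opens the strained trans-fused lactone and the butenolide; on mild acidification the (Z)-4-hydroxy-2-enoic acid should reclose to the butenolide, while the 6-hydroxy acid, whose lactone would be trans-fused to both rings, should stay open.

## Compound list

1 | prop-2-yn-1-ol | C#CCO | starting material
2 | alkenylalane: (E)-3-(dimethylalumanyl)-2-methylprop-2-enyl dimethylaluminium alkoxide | C[Al](C)/C=C(\C)CO[Al](C)C | intermediate
3 | (E)-3-iodo-2-methylprop-2-en-1-ol | I/C=C(\C)CO | intermediate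
4 | 1-{[(E)-3-iodo-2-methylprop-2-enyl]oxymethyl}-4-methoxybenzene | COc1ccc(COC/C(C)=C/I)cc1 | intermediate
5 | ethyl 2-(2-methyl-1,3-dioxolan-2-yl)acetate | CCOC(=O)CC1(C)OCCO1 | starting material
6 | N-methoxy-N-methyl-2-(2-methyl-1,3-dioxolan-2-yl)acetamide | CON(C)C(=O)CC1(C)OCCO1 | intermediate
7 | (E)-alkenyllithium from 4 | COc1ccc(COC/C(C)=C/[Li])cc1 | intermediate
8 | (3E)-5-[(4-methoxyphenyl)methoxy]-4-methyl-1-(2-methyl-1,3-dioxolan-2-yl)pent-3-en-2-one | COc1ccc(COC/C(C)=C/C(=O)CC2(C)OCCO2)cc1 | intermediate
9 | (2S,3E)-5-[(4-methoxyphenyl)methoxy]-4-methyl-1-(2-methyl-1,3-dioxolan-2-yl)pent-3-en-2-ol | COc1ccc(COC/C(C)=C/[C@@H](O)CC2(C)OCCO2)cc1 | intermediate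
10 | (E)-2-methylpenta-2,4-dienoic acid | C=C/C=C(\C)C(=O)O | starting material
11 | dienoate ester of 9 (4-methoxybenzyl ether) | C=C/C=C(\C)C(=O)O[C@@H](CC1(C)OCCO1)/C=C(\C)COCc1ccc(OC)cc1 | intermediate
12 | dienoate ester with free allylic alcohol | C=C/C=C(\C)C(=O)O[C@@H](CC1(C)OCCO1)/C=C(\C)CO | intermediate
13 | (2S,3E)-4-methyl-1-(2-methyl-1,3-dioxolan-2-yl)-5-oxopent-3-en-2-yl (E)-2-methylpenta-2,4-dienoate | C=C/C=C(\C)C(=O)O[C@@H](CC1(C)OCCO1)/C=C(\C)C=O | intermediate
14 | cycloadduct: ring A cyclohexene trans-fused to the C4–C6 γ-lactone, 10α-formyl | O=C[C@@]1(C)CC=C[C@@]2(C)C(=O)O[C@@H](CC3(C)OCCO3)[C@H]12 | intermediate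
15 | saturated lactone aldehyde | O=C[C@@]1(C)CCC[C@@]2(C)C(=O)O[C@@H](CC3(C)OCCO3)[C@H]12 | intermediate
16 | (E)-vinyl sulfone with dioxolane arm | O=S(=O)(/C=C/[C@@]1(C)CCC[C@@]2(C)C(=O)O[C@@H](CC3(C)OCCO3)[C@H]12)c1ccccc1 | intermediate
17 | keto vinyl sulfone | O=S(=O)(/C=C/[C@@]1(C)CCC[C@@]2(C)C(=O)O[C@@H](CC(C)=O)[C@H]12)c1ccccc1 | intermediate
18 | tricyclic lactone sulfone (8α-OH, 8β-CH3, 9β-CH2SO2Ph) | O=S(=O)(C[C@@H]1[C@@]2(C)CCC[C@@]3(C)C(=O)O[C@H]([C@H]23)C[C@@]1(C)O)c1ccccc1 | intermediate
19 | 2-ethenyl-2-methyl-1,3-dioxolane | C=CC1(C)OCCO1 | starting material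
20 | rac-2-methyl-2-(oxiran-2-yl)-1,3-dioxolane | CC1(OCCO1)C1CO1 | intermediate
21 | (R)-2-methyl-2-(oxiran-2-yl)-1,3-dioxolane | CC1(OCCO1)[C@H]1CO1 | intermediate
22 | (E)-alkenylmagnesium chloride from 4 | COc1ccc(COC/C(C)=C/[Mg]Cl)cc1 | intermediate
23 | (1R,3E)-5-[(4-methoxyphenyl)methoxy]-4-methyl-1-(2-methyl-1,3-dioxolan-2-yl)pent-3-en-1-ol | COc1ccc(COC/C(C)=C/C[C@@H](O)C2(C)OCCO2)cc1 | intermediate
24 | triethylsilyl ether of 23 | COc1ccc(COC/C(C)=C/C[C@@H](O[Si](CC)(CC)CC)C2(C)OCCO2)cc1 | intermediate
25 | (2E,5R)-2-methyl-5-(2-methyl-1,3-dioxolan-2-yl)-5-(triethylsilyloxy)pent-2-en-1-ol | OC/C(C)=C/C[C@@H](O[Si](CC)(CC)CC)C1(C)OCCO1 | intermediate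
26 | {[(1R,3E)-5-bromo-4-methyl-1-(2-methyl-1,3-dioxolan-2-yl)pent-3-enyl]oxy}triethylsilane | BrC/C(C)=C/C[C@@H](O[Si](CC)(CC)CC)C1(C)OCCO1 | intermediate
27 | dilithio derivative of 18 (C11 carbanion, C8 alkoxide) | [Li]C([C@@H]1[C@@]2(C)CCC[C@@]3(C)C(=O)O[C@H]([C@H]23)C[C@@]1(C)O[Li])S(=O)(=O)c1ccccc1 | intermediate
28 | coupled sulfone (C11 epimers) | O=S(=O)(C(C/C(C)=C/C[C@@H](O[Si](CC)(CC)CC)C1(C)OCCO1)[C@@H]1[C@@]2(C)CCC[C@@]3(C)C(=O)O[C@H]([C@H]23)C[C@@]1(C)O)c1ccccc1 | intermediate
29 | desulfonylated lactone (C17 dioxolane, 16-O-triethylsilyl) | CC1(OCCO1)[C@H](O[Si](CC)(CC)CC)C/C=C(\C)CC[C@@H]1[C@@]2(C)CCC[C@@]3(C)C(=O)O[C@H]([C@H]23)C[C@@]1(C)O | intermediate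
30 | α-hydroxy ketone (16R) on the tricyclic lactone | CC(=O)[C@H](O)C/C=C(\C)CC[C@@H]1[C@@]2(C)CCC[C@@]3(C)C(=O)O[C@H]([C@H]23)C[C@@]1(C)O | intermediate
31 | phosphoranylidene acetate of 30 | O=C(C=P(c1ccccc1)(c1ccccc1)c1ccccc1)O[C@@H](C(C)=O)C/C=C(\C)CC[C@@H]1[C@@]2(C)CCC[C@@]3(C)C(=O)O[C@H]([C@H]23)C[C@@]1(C)O | intermediate
32 | butenolide lactone (target with the C4/C6 γ-lactone closed) | CC1=CC(=O)O[C@@H]1C/C=C(\C)CC[C@@H]1[C@@]2(C)CCC[C@@]3(C)C(=O)O[C@H]([C@H]23)C[C@@]1(C)O | intermediate
33 | dilithium dicarboxylate (both lactones open) | [Li+].[Li+].[O-]C(=O)/C=C(C)\[C@H](O)C/C=C(\C)CC[C@@H]1[C@@]2(C)CCC[C@@](C)(C([O-])=O)[C@@H]2[C@@H](O)C[C@@]1(C)O | intermediate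
34 | CNP0387770.1 | CC1=CC(=O)O[C@@H]1C/C=C(\C)CC[C@@H]1[C@@]2(C)CCC[C@@](C)(C(=O)O)[C@@H]2[C@@H](O)C[C@@]1(C)O | target

## Step count and risks

Total: 24 steps. Longest linear sequence: 17 steps (1, 2, 4–13, 20–24).

**Step 9 (key).** The most likely failures are competition from the endo-tether mode and slow cycloaddition. The endo-tether mode would give the C4 epimer with a cis-fused lactone, and that epimer cannot be corrected later. The cycloaddition may be slow because the tether forces the ester-bearing diene terminus onto the β-carbon of the enal against the polarity preference; long exposure to Me2AlCl could then open the dioxolane. Fallback: the route leaves at ether 11, which is cyclised without Lewis acid in toluene with BHT at 190 °C in a sealed tube, to give the 4-methoxybenzyl ether cycloadduct F1. Hydrogenation over Pd(OH)2/C saturates C2=C3 and removes the benzyl-type ether to give alcohol F2, and Dess–Martin oxidation returns to aldehyde 15. This changes the electronic mode (an unactivated dienophile, no acid), but the fusion ratio then rests on sterics alone.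

**Step 13.** SmI2 may simply reduce the vinyl sulfone or the ketone without ring closure, and if closure occurs the C8 selectivity may erode, since it rests on the equatorial preference of the samarium-bound oxygen. Fallback: from 17, soft enolisation (TBSOTf, Et3N) gives silyl enol ether F3 (regio- and geometric isomers converge). Hydrogen-atom transfer with Fe(acac)3 and PhSiH3 in ethanol generates the same tertiary α-silyloxy C8 radical, which closes onto the vinyl sulfone to give silyl ether F4. HF·pyridine returns to 18. The radical is made here without a reducing metal, and the bulky silyloxy group should reinforce the equatorial oxygen.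

**Step 23.** The α-hydroxy ketone may lose configurational purity at C16 (enolisation or acyloin shift) under the warm, weakly basic ylide conditions, and some acylation of the 8-OH is possible. Fallback: from 30, acylation with diethylphosphonoacetic acid and DCC at 0 °C gives phosphonoacetate F5, and an intramolecular Horner–Wadsworth–Emmons reaction with LiCl and i-Pr2NEt in MeCN at 0 °C returns to 32.

**Step 24.** Before the butenolide opens, hydroxide may deprotonate C16 and erode its configuration; the hindered lactone may open slowly; and over-acidification may reclose it. Fallback: the route leaves at 29, where the side chain is still base-stable. Saponification followed by alkylation of the carboxylate with allyl bromide gives allyl ester F6, and allyl chloroformate with pyridine and DMAP gives the 6-O-allyl carbonate F7. Dilute HCl then gives α-hydroxy ketone F8, and the ketene ylide gives butenolide F9. Pd(PPh3)4 (zerovalent palladium) with morpholine removes both allyl groups under neutral conditions to give 34, so the butenolide never meets hydroxide.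

## Further compounds

F1 | step 9 | 4-methoxybenzyl ether cycloadduct (C2=C3 alkene, 10α-CH2O-PMB) | COc1ccc(COC[C@@]2(C)CC=C[C@@]3(C)C(=O)O[C@@H](CC4(C)OCCO4)[C@H]23)cc1
F2 | step 9 | saturated lactone primary alcohol (10α-CH2OH) | OC[C@@]1(C)CCC[C@@]2(C)C(=O)O[C@@H](CC3(C)OCCO3)[C@H]12
F3 | step 13 | tert-butyldimethylsilyl enol ether of 17 | O=S(=O)(/C=C/[C@@]1(C)CCC[C@@]2(C)C(=O)O[C@@H](C=C(C)O[Si](C)(C)C(C)(C)C)[C@H]12)c1ccccc1
F4 | step 13 | 8-O-tert-butyldimethylsilyl ether of 18 | O=S(=O)(C[C@@H]1[C@@]2(C)CCC[C@@]3(C)C(=O)O[C@H]([C@H]23)C[C@@]1(C)O[Si](C)(C)C(C)(C)C)c1ccccc1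
F5 | step 23 | 16-O-(diethylphosphonoacetyl) derivative of 30 | CCOP(=O)(CC(=O)O[C@@H](C(C)=O)C/C=C(\C)CC[C@@H]1[C@@]2(C)CCC[C@@]3(C)C(=O)O[C@H]([C@H]23)C[C@@]1(C)O)OCC
F6 | step 24 | allyl ester of the ring-opened hydroxy acid from 29 | CC1(OCCO1)[C@H](O[Si](CC)(CC)CC)C/C=C(\C)CC[C@@H]1[C@@]2(C)CCC[C@@](C)(C(=O)OCC=C)[C@@H]2[C@@H](O)C[C@@]1(C)O
F7 | step 24 | 6-O-allyl carbonate of F6 | CC1(OCCO1)[C@H](O[Si](CC)(CC)CC)C/C=C(\C)CC[C@@H]1[C@@]2(C)CCC[C@@](C)(C(=O)OCC=C)[C@@H]2[C@@H](OC(=O)OCC=C)C[C@@]1(C)O
F8 | step 24 | α-hydroxy ketone with allyl ester and allyl carbonate | CC(=O)[C@H](O)C/C=C(\C)CC[C@@H]1[C@@]2(C)CCC[C@@](C)(C(=O)OCC=C)[C@@H]2[C@@H](OC(=O)OCC=C)C[C@@]1(C)O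
F9 | step 24 | butenolide with allyl ester and allyl carbonate | CC1=CC(=O)O[C@@H]1C/C=C(\C)CC[C@@H]1[C@@]2(C)CCC[C@@](C)(C(=O)OCC=C)[C@@H]2[C@@H](OC(=O)OCC=C)C[C@@]1(C)O
A1 | alternative 1 | (E)-homoallylic alcohol with masked methyl ketone on the 8-O-triethylsilyl decalin lactone | CC1(OCCO1)[C@H](O)C/C=C(\C)CC[C@@H]2[C@@]3(C)CCC[C@@](C)(C(=O)O4)[C@@H]3[C@@H]4C[C@@]2(C)O[Si](CC)(CC)CC
A2 | alternative 1 | 9β-(but-3-ynyl) 8-O-triethylsilyl decalin lactone | C#CCC[C@@H]1[C@@]2(C)CCC[C@@](C)(C(=O)O3)[C@@H]2[C@@H]3C[C@@]1(C)O[Si](CC)(CC)CC
A3 | alternative 2 | β-face cyclopropane across C5–C10 with 6β-hydroxyl | c1ccccc1COCC[C@@H]2[C@@]35C[C@@]5([C@H](O)CC24OCCO4)[C@](C)(C(=O)OC)CCC3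
A4 | alternative 3 | trans-octalin methyl ester with 6-O-silyl ether and 8,11-acetonide | CC1(C)OC[C@@H]2[C@@]3(C)C=CC[C@@](C)(C(=O)OC)[C@@H]3[C@@H](O[Si](C)(C)C(C)(C)C)C[C@@]2(C)O1
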